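**Strategy**

Everything rests on the bond between the vinyl carbon C7 and the quaternary ring carbon C6. C6 and C3, the two oxygen-bearing carbons of the 1,2-dioxane ring, stand 1,4 to each other, so one extra oxygen can tie them into a strained bicyclic ozonide (2,3,7-trioxabicyclo[2.2.1]heptane). In the key step an (E)-alkenylalane, made in the flask by methylalumination of an enyne, opens this ether bridge at the tertiary bridgehead C6 and hands over its alkenyl group on the face the oxygen leaves. One operation gives the C6–C7 bond, the C8 methyl group, the E alkene and the C6 stereocentre, and leaves a C3 lactol for the acetic acid arm.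

Key step: step 9

Numbering of the target used below: C1 carboxyl, C2 methylene, C3–C6 ring carbons (O2 on C3, O1 on C6, O7 the temporary bridging oxygen), C7=C8 trisubstituted alkene, C10 side-chain stereocentre, C11=C12 disubstituted alkene.

Assumption: the facial sense of the two catalysts (amino alcohol in step 1, phosphoramidite in step 6) is taken from their usual models; if either delivers the antipode, the enantiomeric ligand is used.

Remark: lactol 22 and methyl acetal 24 are drawn as the anomers the mechanism delivers; anomerisation at C3 is harmless because C3 is ionised in step 11.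

**Route**

Step 1
Reactants: 1 (E)-pent-2-enal; 2 diethylzinc
Product: 3 (3R,4E)-hept-4-en-3-ol
Conditions: (+)-MIB (4 mol %), hexane, 0 °C
Reagents that add atoms: 2 diethylzinc, CC[Zn]CC
Why: Amino-alcohol-catalysed enantioselective 1,2-addition of a dialkylzinc to an enal, in which the chiral zinc aminoalkoxide selects the aldehyde face and sets the carbinol centre as R.

Step 2
Reactants: 3 (3R,4E)-hept-4-en-3-ol; 4 triethyl orthoacetate
Product: 5 ethyl (3R,4E)-3-ethylhept-4-enoate
Conditions: EtCO2H (cat.), 140 °C, EtOH distilled off
Reagents that add atoms: 4 triethyl orthoacetate, CC(OCC)(OCC)OCC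
Why: Johnson–Claisen rearrangement through a chair transition state with the carbinol ethyl group equatorial, which transfers the C–O chirality to the new C–C bond (3R, the future C10) and gives the E alkene.

Step 3
Reactants: 5 ethyl (3R,4E)-3-ethylhept-4-enoate
Product: 6 (3R,4E)-3-ethylhept-4-enal
Conditions: DIBAL-H, CH2Cl2, −78 °C; Rochelle salt
Reagents that add atoms: none
Why: Partial ester reduction with DIBAL-H stops at the aluminium hemiacetal at −78 °C and releases the aldehyde on work-up; the β-stereocentre is not touched.

Step 4
Reactants: 6 (3R,4E)-3-ethylhept-4-enal; 7 dimethyl (1-diazo-2-oxopropyl)phosphonate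
Product: 8 (4R,5E)-4-ethyloct-5-en-1-yne
Conditions: K2CO3, MeOH, 0 °C → rt
Reagents that add atoms: 7 dimethyl (1-diazo-2-oxopropyl)phosphonate, CC(=O)C(=[N+]=[N-])P(=O)(OC)OC
Why: Seyferth–Gilbert homologation with the Ohira–Bestmann reagent converts the aldehyde into the terminal alkyne under mild base that leaves the β-stereocentre and the E alkene alone.

Step 5
Reactants: 10 2,2-dimethoxyacetaldehyde; 9 diethyl (2-oxobutyl)phosphonate
Product: 11 (4E)-6,6-dimethoxyhex-4-en-3-one
Conditions: K2CO3, H2O/THF, rt
Reagents that add atoms: 9 diethyl (2-oxobutyl)phosphonate, CCC(=O)CP(=O)(OCC)OCC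
Why: Horner–Wadsworth–Emmons olefination with a stabilised β-ketophosphonate should give the E enone, with the second aldehyde of glyoxal kept as its dimethyl acetal.

Step 6
Reactants: 11 (4E)-6,6-dimethoxyhex-4-en-3-one; 2 diethylzinc
Product: 12 (5R)-5-(dimethoxymethyl)heptan-3-one
Conditions: Cu(OTf)2 (2 mol %), BINOL-derived phosphoramidite (4 mol %), toluene, −30 °C; aq. NH4Cl
Reagents that add atoms: 2 diethylzinc, CC[Zn]CC
Why: Copper-catalysed asymmetric conjugate addition of diethylzinc, in which the chiral phosphoramidite–copper complex selects the enone face and sets the β-carbon (the future C4) as R.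

Step 7
Reactants: 12 (5R)-5-(dimethoxymethyl)heptan-3-one; 13 O-methylhydroxylamine hydrochloride; 14 water
Product: 16 (2R)-2-ethyl-4-(methoxyimino)hexanal, via oxime acetal 15 (not isolated)
Conditions: pyridine, MeOH, rt; then Amberlyst-15, acetone/H2O, rt
Reagents that add atoms: 13 O-methylhydroxylamine hydrochloride, CON.Cl; 14 water, O
Why: Oxime ether condensation at the ketone followed by mild acid-catalysed acetal hydrolysis, which the O-methyl oxime survives; the aldehyde is used at once so that its α-stereocentre is not exposed to enolisation.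

Step 8
Reactants: 16 (2R)-2-ethyl-4-(methoxyimino)hexanal; 17 ozone
Product: 19 (1R,4S,5R)-1,5-diethyl-2,3,7-trioxabicyclo[2.2.1]heptane (5-exo-ethyl, ethyl syn to O7), via carbonyl oxide 18 (not isolated)
Conditions: O3, CH2Cl2, −78 °C; N2 purge
Reagents that add atoms: 17 ozone, O=[O+][O-]
Why: Griesbaum-type ozonolysis of the O-methyl ketoxime releases a ketone O-oxide that adds to the tethered aldehyde in an intramolecular [3+2] cycloaddition; a Felkin-type arrangement with the C4 ethyl group turned away from the incoming terminal oxygen should place it exo, syn to the ether bridge, which fixes both bridgeheads relative to C4.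

Step 9
Reactants: 19 (1R,4S,5R)-1,5-diethyl-2,3,7-trioxabicyclo[2.2.1]heptane; 8 (4R,5E)-4-ethyloct-5-en-1-yne; 20 trimethylaluminium
Product: 22 (3S,4R,6R)-4,6-diethyl-6-[(1E,4R,5E)-4-ethyl-2-methylocta-1,5-dien-1-yl]-1,2-dioxan-3-ol, via alkenylalane 21 (not isolated)
Conditions: 8, AlMe3, Cp2ZrCl2 (20 mol %), CH2Cl2, rt; volatiles off, hexane extract; then 19, CH2Cl2/hexane, −78 → −30 °C; Rochelle salt
Reagents that add atoms: 20 trimethylaluminium, C[Al](C)C
Why: Proposed new method: Zr-catalysed syn-methylalumination of the terminal alkyne of 8 gives the (E)-alkenyldimethylalane 21, whose Lewis-acidic aluminium binds the ether oxygen O7 of ozonide 19 and breaks the O7–C6 bond at the tertiary bridgehead, giving the cyclic C6 peroxycarbenium ion paired with an alkenyl aluminate on the C3 oxygen, which passes its alkenyl group to C6 inside the ion pair. The closest known reactions are the retentive opening of bicyclic ketals by DIBAL-H and trialkylalanes, the Lewis-acid-mediated allylation of ozonides and peroxyketals through peroxycarbenium ions, and the alane substitution of artemisinin-type acetals with the O–O bond intact. No ring is closed: the [2.2.1] bicycle is opened to the monocyclic 1,2-dioxane and the relief of its strain drives the ionisation. C6 is controlled by the bridge, because the alkenyl group enters on the face that O7 leaves, cis to the C3 oxygen and therefore, in the exo ozonide, cis to the C4 ethyl group, a relationship that undirected axial attack on the free cation would not give; the E geometry of C7=C8 comes from syn-carbometalation and transfer with retention. The step needs cleavage of O7–C6 and not of O7–C3 or of a peroxide bond, and alkenyl not methyl transfer; the first is secured by the more basic ether oxygen and the tertiary, better stabilised bridgehead, the second by the higher migratory aptitude of the sp2 ligand, by stripping excess AlMe3 before the addition and by a donor-free solvent that keeps the ion pair tight.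

Step 10
Reactants: 22 (3S,4R,6R)-4,6-diethyl-6-[(1E,4R,5E)-4-ethyl-2-methylocta-1,5-dien-1-yl]-1,2-dioxan-3-ol; 23 methanol
Product: 24 (3S,4R,6R)-4,6-diethyl-6-[(1E,4R,5E)-4-ethyl-2-methylocta-1,5-dien-1-yl]-3-methoxy-1,2-dioxane
Conditions: PPTS (cat.), MeOH, 4 Å MS, rt
Reagents that add atoms: 23 methanol, CO
Why: Acid-catalysed acetalisation of the cyclic peroxy hemiacetal gives the methyl peroxyacetal as a leaving group under conditions too mild to ionise the tertiary allylic C6–O bond, and avoids amine bases that fragment peroxides bearing an α-hydrogen.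

Step 11
Reactants: 24 (3S,4R,6R)-4,6-diethyl-6-[(1E,4R,5E)-4-ethyl-2-methylocta-1,5-dien-1-yl]-3-methoxy-1,2-dioxane; 25 1-(tert-butyldimethylsilyloxy)-1-methoxyethene
Product: 26 methyl 2-[(3R,4R,6R)-4,6-diethyl-6-[(1E,4R,5E)-4-ethyl-2-methylocta-1,5-dien-1-yl]-1,2-dioxan-3-yl]acetate
Conditions: TMSOTf (0.3 equiv), CH2Cl2, −78 °C
Reagents that add atoms: 25 1-(tert-butyldimethylsilyloxy)-1-methoxyethene, C=C(OC)O[Si](C)(C)C(C)(C)C
Why: Lewis-acid ionisation of the methoxy peroxyacetal gives the C3 peroxycarbenium ion, which the silyl ketene acetal traps in a Mukaiyama-type addition; attack should be axial on the half-chair that keeps C4-ethyl and C6-alkenyl equatorial (their syn-diaxial alternative is prohibitive) and on the face away from the axial C6 ethyl group, so the acetate arm enters cis to C4-ethyl and sets C3 as R.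

Step 12
Reactants: 26 methyl 2-[(3R,4R,6R)-4,6-diethyl-6-[(1E,4R,5E)-4-ethyl-2-methylocta-1,5-dien-1-yl]-1,2-dioxan-3-yl]acetate; 27 lithium hydroxide
Product: 28 2-[(3R,4R,6R)-4,6-diethyl-6-[(1E,4R,5E)-4-ethyl-2-methylocta-1,5-dien-1-yl]-1,2-dioxan-3-yl]acetic acid
Conditions: LiOH, THF/H2O, 0 °C; 1 M HCl to pH 3
Reagents that add atoms: 27 lithium hydroxide, [Li+].[OH-]
Why: Saponification by hydroxide attack at the ester carbonyl should be faster than α-deprotonation, so the β-peroxy ester is hydrolysed without retro-oxa-Michael opening of the ring, and the dialkyl peroxide is stable to cold aqueous base.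

**Compound list**

1 | (E)-pent-2-enal | CC/C=C/C=O | starting material
2 | diethylzinc | CC[Zn]CC | starting material
3 | (3R,4E)-hept-4-en-3-ol | CC[C@@H](O)/C=C/CC | intermediate
4 | triethyl orthoacetate | CC(OCC)(OCC)OCC | starting material
5 | ethyl (3R,4E)-3-ethylhept-4-enoate | CCOC(=O)C[C@@H](CC)/C=C/CC | intermediate
6 | (3R,4E)-3-ethylhept-4-enal | O=CC[C@@H](CC)/C=C/CC | intermediate
7 | dimethyl (1-diazo-2-oxopropyl)phosphonate | CC(=O)C(=[N+]=[N-])P(=O)(OC)OC | starting material
8 | (4R,5E)-4-ethyloct-5-en-1-yne | C#CC[C@@H](CC)/C=C/CC | intermediate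
9 | diethyl (2-oxobutyl)phosphonate | CCC(=O)CP(=O)(OCC)OCC | starting material
10 | 2,2-dimethoxyacetaldehyde | COC(OC)C=O | starting material
11 | (4E)-6,6-dimethoxyhex-4-en-3-one | CCC(=O)/C=C/C(OC)OC | intermediate
12 | (5R)-5-(dimethoxymethyl)heptan-3-one | CCC(=O)C[C@@H](CC)C(OC)OC | intermediate
13 | O-methylhydroxylamine hydrochloride | CON.Cl | starting material
14 | water | O | starting material
15 | (5R)-5-(dimethoxymethyl)heptan-3-one O-methyl oxime (E/Z mixture) | CCC(=NOC)C[C@@H](CC)C(OC)OC | intermediate
16 | (2R)-2-ethyl-4-(methoxyimino)hexanal | CCC(=NOC)C[C@@H](CC)C=O | intermediate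
17 | ozone | O=[O+][O-] | starting material
18 | (2R)-2-ethyl-4-oxohexanal 4-O-oxide (ketone carbonyl oxide) | CCC(=[O+][O-])C[C@@H](CC)C=O | intermediate
19 | (1R,4S,5R)-1,5-diethyl-2,3,7-trioxabicyclo[2.2.1]heptane (5-exo-ethyl) | O1[C@@]2(CC)C[C@@H](CC)[C@@H]1OO2 | intermediate
20 | trimethylaluminium | C[Al](C)C | starting material
21 | dimethyl[(1E,4R,5E)-4-ethyl-2-methylocta-1,5-dien-1-yl]alane | C[Al](C)/C=C(C)/C[C@@H](CC)/C=C/CC | intermediate
22 | (3S,4R,6R)-4,6-diethyl-6-[(1E,4R,5E)-4-ethyl-2-methylocta-1,5-dien-1-yl]-1,2-dioxan-3-ol | CC/C=C/[C@H](CC)C/C(C)=C/[C@@]1(CC)C[C@@H](CC)[C@@H](O)OO1 | intermediate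
23 | methanol | CO | starting material
24 | (3S,4R,6R)-4,6-diethyl-6-[(1E,4R,5E)-4-ethyl-2-methylocta-1,5-dien-1-yl]-3-methoxy-1,2-dioxane | CC/C=C/[C@H](CC)C/C(C)=C/[C@@]1(CC)C[C@@H](CC)[C@@H](OC)OO1 | intermediate
25 | 1-(tert-butyldimethylsilyloxy)-1-methoxyethene | C=C(OC)O[Si](C)(C)C(C)(C)C | starting material
26 | methyl 2-[(3R,4R,6R)-4,6-diethyl-6-[(1E,4R,5E)-4-ethyl-2-methylocta-1,5-dien-1-yl]-1,2-dioxan-3-yl]acetate | CC/C=C/[C@H](CC)C/C(C)=C/[C@@]1(CC)C[C@@H](CC)[C@@H](CC(=O)OC)OO1 | intermediate
27 | lithium hydroxide | [Li+].[OH-] | starting material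
28 | 2-[(3R,4R,6R)-4,6-diethyl-6-[(1E,4R,5E)-4-ethyl-2-methylocta-1,5-dien-1-yl]-1,2-dioxan-3-yl]acetic acid | CC/C=C/[C@H](CC)C/C(C)=C/[C@@]1(CC)C[C@@H](CC)[C@@H](CC(=O)O)OO1 | target

**Summary**

Total step count: 12. Longest linear sequence: 8 steps (steps 5–12; the side-chain branch, steps 1–4 then 9–12, is equally long).

Steps most likely to fail:

1. Step 9 (Proposed new method). The alane may reduce or cleave the O–O bond, may transfer methyl in place of alkenyl, or may open the bridge through a free, solvent-separated cation; in the last case the alkenyl group would enter anti to the C4 ethyl group and give the C6 epimer. The fallback uses known chemistry, sets out from 8 and 12 and comes back to the route at 24. Alkyne 8 is methylaluminated as before and the alane is quenched with iodine to give (1E,4R,5E)-4-ethyl-1-iodo-2-methylocta-1,5-diene F1. Iodine–lithium exchange (t-BuLi, Et2O, −78 °C) and addition of the alkenyllithium to the ketone of 12 should give the tertiary allylic alcohol (2R,5E,8R,9E)-2,4,8-triethyl-1,1-dimethoxy-6-methyldodeca-5,9-dien-4-ol F2 as a mixture of C6 epimers. Ethereal H2O2 with catalytic acid (perhydrolysis of the acetal, then SN1 capture of the tertiary allylic cation by the hydroperoxide) should close the dioxane to 24 and its C6 epimer, which would be separated before step 11. C6 is not controlled on this path.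

2. Step 8. The intramolecular cycloaddition may show poor facial selectivity (exo versus endo ethyl), the ketone oxide may oligomerise before it finds the aldehyde, and the α-branched aldehyde 16 may partly epimerise before ozonolysis. The fallback sets out from 12 and comes back at 19 without ozone. Treatment of 12 with ethereal H2O2 and BF3·OEt2 (stepwise peroxyketalisation of ketone and acetal under thermodynamic control) should give 19 together with the endo isomer (1S,4R,5R)-1,5-diethyl-2,3,7-trioxabicyclo[2.2.1]heptane F4. The two would be separated by chromatography and F4 resubmitted to the same acid conditions for re-equilibration.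

3. Step 11. The Lewis acid may ionise the tertiary allylic C6–O1 bond in competition with the C3 acetal, and facial selectivity at C3 may erode. The fallback sets out from 22 and comes back at 26. The ring-opened hydroperoxy aldehyde form of lactol 22 is olefinated with methyl (triphenylphosphoranylidene)acetate (Wittig) to give methyl (2E,4R,6R,7E,10R,11E)-4,6,10-triethyl-6-hydroperoxy-8-methyltetradeca-2,7,11-trienoate F5. Intramolecular oxa-Michael addition of the hydroperoxide (Et2NH, CF3CH2OH, 6-exo-trig) then closes the ring to 26. The C3 epimers would be separated, and the undesired one could be resubmitted because the Michael step is reversible under these conditions.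

Further compounds
F1 | step 9 | (1E,4R,5E)-4-ethyl-1-iodo-2-methylocta-1,5-diene | I/C=C(C)/C[C@@H](CC)/C=C/CC
F2 | step 9 | (2R,5E,8R,9E)-2,4,8-triethyl-1,1-dimethoxy-6-methyldodeca-5,9-dien-4-ol (C4 epimers) | CC/C=C/[C@H](CC)C/C(C)=C/C(O)(CC)C[C@@H](CC)C(OC)OC
F4 | step 8 | (1S,4R,5R)-1,5-diethyl-2,3,7-trioxabicyclo[2.2.1]heptane (5-endo-ethyl) | O1[C@]2(CC)C[C@@H](CC)[C@H]1OO2
F5 | step 11 | methyl (2E,4R,6R,7E,10R,11E)-4,6,10-triethyl-6-hydroperoxy-8-methyltetradeca-2,7,11-trienoate | CC/C=C/[C@H](CC)C/C(C)=C/[C@@](OO)(CC)C[C@@H](CC)/C=C/C(=O)OC
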